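Per equivalent of Z and per hour, a steady fraction of the J in these flasks goes on to L at this X charge, and that fraction is what I read from the runs and carry to Tuesday's flask.

| flask | X | Z | remark | time |
|---|---|---|---|---|
| theta | 0.48 M | 0.43 equiv | run made earlier |  |
| eta | 0.48 M | 1.1 equiv | run made earlier |  |
| zeta | 0.48 M | 2.4 equiv | run made earlier |  |
| Saturday's | 0.48 M | 1.50 equiv |  | 25 h |
| Tuesday's | 0.48 M | 2.50 equiv |  | 25 h |
| Friday's | 0.48 M | 0.500 equiv |  | 25 h |

| run | time / h | L / % | X / % |
|---|---|---|---|
| theta | 2.00 | 0 | 57 |
| theta | 4.00 | 3 | 57 |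
| theta | 8.00 | 3 | 58 |
| theta | 12.0 | 0 | 55 |
| theta | 25.0 | 5 | 57 |
| eta | 2.00 | 4 | 19 |
| eta | 6.00 | 13 | 8 |
| eta | 12.0 | 15 | 7 |
| eta | 20.0 | 15 | 4 |
| eta | 25.0 | 19 | 6 |
| zeta | 5.00 | 55 | 2 |
| zeta | 10.0 | 72 | 4 |
| zeta | 15.0 | 83 | 3 |
| zeta | 20.0 | 88 | 1 |
| zeta | 25.0 | 89 | 1 |

(standard deviation of a reading: 2 percentage points)

- a reading or a percentage of L counts all its forms, free or not

1. which of these holds the largest part of the X at the end of Saturday's (J / L / X)
2. which of these holds the largest part of the X at the end of Tuesday's (J / L / X)
3. which of these holds the largest part of the X at the end of Friday's (J / L / X)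
4. how much L is there at the end of Tuesday's, in percent of the X charged

The runs read as X + Z → J, then J + Z → L. In zeta, X is down to 2 % at 5.00 h, so I take the first step as over at the start and compute only the small remainder j, the fraction of the charge still J. With D the Z beyond two equivalents, the rate κ·j·(j + D) integrates to j = D / ((1 + D)·exp(κDt) − 1). Zeta's reading of 88 % L at 20.0 h, the rest taken as J, gives the second-step constant κ, the fraction of J converted per hour per equivalent of Z: 0.141 h⁻¹.

For Tuesday's flask there are two pseudo-first-order extremes. With Z held at the 1.50 equivalents left after the first step, j at 25 h is 0.501 %; with Z held at the 0.500 equivalents left once all the J has reacted, it is 17.1 %. Z falls from the first level towards the second, so the flask lies between them, and the integrated form gives j = 6.44 %, hence L 93.6 %, with J far behind. On Saturday's flask the Z beyond one equivalent is 0.500, which caps L at that fraction of the charge, so I expect J to lead. On Friday's flask Z is the limiting reagent, and each L made adds to X's lead over J.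

The forecast names J, L and X for Saturday's, Tuesday's and Friday's, with 92 % L on Tuesday's (88 % to 96 %), “allowing for the late flattening”, a little below my figure.

The flasks give J, L and X, with 94.8 % L on Tuesday's.

    Q ⇌ L, rate k1*(cs1 - [L]) while solid is left; crystals form when [L] > cs1 (solubility = 0.400 M, k = 0.170 s⁻¹)
    X + Z → J (k = 0.00110 M⁻¹ s⁻¹)
    Z + J → L (k = 9.10 × 10⁻⁵ M⁻¹ s⁻¹)

Tuesday's flask holds 5.23 % J against my 6.44 %, a gap of 1.2 percentage points. It also holds Q, crystals of L, at 11.4 % of the charge, inside the 94.8 %, and the saturation of L makes no difference to the total. For a neighbouring flask, Tuesday's with 0.19 M X at the same equivalents and time, I scale κ by the ratio of X charges to 0.0559 h⁻¹. The same form gives j = 24.8 %, so L 75.2 %. That neighbouring flask gives 77.5 % L, with 0 % Q.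

All runs come from a simulation from invented constants; the scatter is artificial.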